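**Plan**

- Retrosynthesis: the dihydropyran ring is opened by a retro-oxa-Diels–Alder cut of O1–C2 and C3–C4 into an o-quinone methide and an (E)-styrene. Both derive from one carbinol by loss of water, and the carbinol is cut at its carbinol–isobutyl bond to triformylphloroglucinol and isobutylmagnesium bromide.
- Enabling feature: both halves of the target are the same side-chain-alkylated diformylphloroglucinol at the same oxidation level. One appears as the heterodiene O1=C8a–C4a=C4 of ring A (the chroman benzo ring, isobutyl on C4); the other as its tautomer, the C2=C3 styrene carrying ring B (the pendant aryl group). Every carbon of both benzene rings is substituted, so only the alkene can attack the quinone methide at carbon.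
- Forward: Grignard mono-addition makes the C4–isobutyl bond; part of the carbinol is dehydrated thermally, through the Z quinone methide, to the styrene; the acid-catalysed cross cycloaddition of the E quinone methide with the styrene closes the dihydropyran ring last. No protecting groups are used.
- Stereochemistry: 2,3-trans comes from the E alkene; 3,4-trans and 2,4-cis come from the E quinone methide (isobutyl outside) reacting through the aryl-endo transition state; the absolute configuration (2R,3R,4R) comes from a chiral N-triflylphosphoramide that holds both partners by hydrogen bonds.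

Key step: step 3

Assumption: the acid is taken to shield one face of the quinone methide well enough that one catalyst enantiomer leads to the (2R,3R,4R) product.

**Route**

Step 1
Reactants: 1 2,4,6-trihydroxybenzene-1,3,5-tricarbaldehyde (triformylphloroglucinol); 2 isobutylmagnesium bromide
Product: 3 racemic 2,4,6-trihydroxy-5-(1-hydroxy-3-methylbutyl)benzene-1,3-dicarbaldehyde
Conditions: 2 (4.2 equiv), THF, −40 to 0 °C; then 0.5 M HCl, 0 °C; used promptly
Reagents that add atoms: isobutylmagnesium bromide (compound 2), CC(C)C[Mg]Br
Why: Grignard 1,2-addition to an unprotected hydroxybenzaldehyde: three equivalents of 2 first form the tris(phenoxide) of 1, whose three formyl groups are equivalent so that mono-addition gives one constitution, the tetra-anionic adduct should resist a second addition, and the carbinol centre is left racemic because steps 2 and 3 erase it.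

Step 2
Reactants: 3 racemic 2,4,6-trihydroxy-5-(1-hydroxy-3-methylbutyl)benzene-1,3-dicarbaldehyde (about half of the material)
Product: 5 2,4,6-trihydroxy-5-[(E)-3-methylbut-1-en-1-yl]benzene-1,3-dicarbaldehyde, via (Z)-o-quinone methide 4 (not isolated)
Conditions: PhMe (0.005 M), 90 °C
Reagents that add atoms: none
Why: Thermal dehydration of an o-hydroxybenzyl alcohol followed by o-quinone methide to o-vinylphenol tautomerization: from the conformer with the carbinol hydrogen in the ring plane, the flanking hydroxyl that hands its proton to the leaving group becomes the carbonyl syn to the side-chain CH2, so the quinone methide should form as the Z isomer 4, in which the inward isobutyl group blocks cycloaddition and a 1,5-hydrogen shift from CH2 to the carbonyl oxygen rearomatizes the ring to the conjugated E alkene (isopropyl outward in the six-membered transition state, also the thermodynamic isomer), while high dilution holds back bimolecular trapping.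

Step 3
Reactants: 3 racemic 2,4,6-trihydroxy-5-(1-hydroxy-3-methylbutyl)benzene-1,3-dicarbaldehyde; 5 2,4,6-trihydroxy-5-[(E)-3-methylbut-1-en-1-yl]benzene-1,3-dicarbaldehyde
Product: 7 sideroxylonal C, via (E)-o-quinone methide 6 (not isolated)
Conditions: 3,3'-bis(2,4,6-triisopropylphenyl)-1,1'-binaphthyl-2,2'-diyl N-triflylphosphoramide (10 mol %, whichever enantiomer leads to 7), 5 Å molecular sieves, CH2Cl2–PhMe 1:1, −30 °C; 3 added slowly to 5 (1.2 equiv)
Reagents that add atoms: none
Why: The acidic N–H of the catalyst ionizes the benzylic hydroxyl of 3, and loss of the proton from the flanking hydroxyl on the side of the carbinol hydrogen (the side open to the bulky catalyst) gives (E)-o-quinone methide 6 hydrogen-bonded at its carbonyl oxygen, while the phosphoryl oxygen of the same catalyst holds an ortho hydroxyl of styrene 5, and an asynchronous inverse-electron-demand oxa-[4+2] cycloaddition then forms C3–C4 slightly ahead of O1–C2. The closest known reaction type is the chiral phosphoric acid or N-triflylphosphoramide-catalysed [4+2] cycloaddition of o-quinone methides, made in situ from o-hydroxybenzyl alcohols, with styrenes and o-hydroxystyrenes to give 2-arylchromans. The dihydropyran ring is the only ring closed, and it closes by intermolecular hetero-Diels–Alder cycloaddition, four atoms (O1, C8a, C4a, C4) coming from 6 and two (C2, C3) from 5, both components reacting suprafacially. C2 and C3 are set trans by the E geometry of 5; C4 is set relative to them by the E geometry of 6 (isobutyl outside, anti to the carbonyl oxygen; the Z tautomer, with the isobutyl group pointing into the heterodiene, is too hindered to cycloadd) and by the aryl-endo approach (ring B stacked on the heterodiene, the usual preference of styrenes, reinforced by the two-point binding), which gives 2,4-cis and 3,4-trans; the absolute configuration follows from the face of 6 left open by the 3,3'-aryl groups of the catalyst. The step needs regio- and chemoselectivity, and the substrate secures both: the electrophilic C4 of 6 meets the nucleophilic β-carbon of 5 and O1 the benzylic carbon, every ring carbon of both partners is substituted so that no Friedel–Crafts pathway exists, and both aryl rings are symmetric so that either oxygen flanking the side chain gives the same product. Styrene 5 is kept in excess and 3 is added slowly so that 6 is trapped as it forms, and the product should not reopen because its C2 aryl group is electron-poor.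

**Compound list**

1 | 2,4,6-trihydroxybenzene-1,3,5-tricarbaldehyde (triformylphloroglucinol) | O=Cc1c(O)c(C=O)c(O)c(C=O)c1O | starting material
2 | isobutylmagnesium bromide | CC(C)C[Mg]Br | starting material
3 | racemic 2,4,6-trihydroxy-5-(1-hydroxy-3-methylbutyl)benzene-1,3-dicarbaldehyde | CC(C)CC(O)c1c(O)c(C=O)c(O)c(C=O)c1O | intermediate
4 | (5Z)-2,4-dihydroxy-5-(3-methylbutylidene)-6-oxocyclohexa-1,3-diene-1,3-dicarbaldehyde (o-quinone methide, isobutyl syn to the ring carbonyl, not isolated) | CC(C)C/C=C1\C(=O)C(C=O)=C(O)C(C=O)=C1O | intermediate
5 | 2,4,6-trihydroxy-5-[(E)-3-methylbut-1-en-1-yl]benzene-1,3-dicarbaldehyde | CC(C)/C=C/c1c(O)c(C=O)c(O)c(C=O)c1O | intermediate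
6 | (5E)-2,4-dihydroxy-5-(3-methylbutylidene)-6-oxocyclohexa-1,3-diene-1,3-dicarbaldehyde (o-quinone methide, isobutyl anti to the ring carbonyl, not isolated) | CC(C)C/C=C1/C(=O)C(C=O)=C(O)C(C=O)=C1O | intermediate
7 | sideroxylonal C, (2R,3R,4R)-2-(3,5-diformyl-2,4,6-trihydroxyphenyl)-5,7-dihydroxy-4-(2-methylpropyl)-3-(propan-2-yl)-3,4-dihydro-2H-chromene-6,8-dicarbaldehyde (2-aryl and 3-isopropyl trans, 3-isopropyl and 4-isobutyl trans, 2-aryl and 4-isobutyl cis) | CC(C)C[C@H]1c2c(O)c(C=O)c(O)c(C=O)c2O[C@@H](c2c(O)c(C=O)c(O)c(C=O)c2O)[C@@H]1C(C)C | target

**Step count and risks**

Total step count: 3. Longest linear sequence: 3 steps (1 to 3 to 5 to 7).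

Steps most likely to fail:

1. Step 3. Part of the cycloaddition may run outside the chiral hydrogen-bonded complex (self-catalysis by the acidic phenols) or through the aryl-exo transition state, which would erode enantiofacial and diastereofacial selectivity. Fallback: setting out from 3 (with 5), the two are combined with an achiral acid (diphenyl phosphate, 10 mol %) in CH2Cl2 at 0 °C. This uncontrolled hetero-Diels–Alder reaction should give, after removal of diastereomers on silica, racemic sideroxylonal C F1. F1 is resolved by preparative chromatography on a cellulose tris(3,5-dimethylphenylcarbamate) phase, and the route is rejoined at 7.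

2. Step 1. A second formyl group may be attacked, β-hydride transfer from the reagent may reduce a formyl group, the polyanionic magnesium salt may mix poorly, or the carbinol may dehydrate during the acidic work-up. Fallback: setting out from 1, the phenols are silylated (TBSCl, imidazole, DMF) to 2,4,6-tris(tert-butyldimethylsilyloxy)benzene-1,3,5-tricarbaldehyde F2. F2 is treated with 2 (1.0 equiv, THF, −78 °C, acetic acid quench at −78 °C to forestall silyl transfer) to give racemic 2,4,6-tris(tert-butyldimethylsilyloxy)-5-(1-hydroxy-3-methylbutyl)benzene-1,3-dicarbaldehyde F3, with unreacted F2 recycled. Desilylation with Et3N·3HF in THF at 0 °C rejoins the route at 3.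

3. Step 2. Proton exchange between the flanking oxygens may turn transient 4 into its E tautomer, which accumulating 5 can trap to give racemic dimers too early, or the alkene may form with incomplete E selectivity. Fallback: setting out from 1, the trisodium salt (NaH, THF–DMSO) is olefinated once with isobutylidenetriphenylphosphorane (Wittig reaction of a non-stabilized ylide) to give 2,4,6-trihydroxy-5-[(Z)-3-methylbut-1-en-1-yl]benzene-1,3-dicarbaldehyde F4. F4 is isomerized with catalytic iodine under visible light to the E alkene, which rejoins the route at 5 without passing through a quinone methide.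

Further compounds
F1 | step 3 | racemic sideroxylonal C (both enantiomers of the 2,3-trans-3,4-trans diastereomer) | CC(C)C[C@H]1c2c(O)c(C=O)c(O)c(C=O)c2O[C@@H](c2c(O)c(C=O)c(O)c(C=O)c2O)[C@@H]1C(C)C.CC(C)C[C@@H]1c2c(O)c(C=O)c(O)c(C=O)c2O[C@H](c2c(O)c(C=O)c(O)c(C=O)c2O)[C@H]1C(C)C
F2 | step 1 | 2,4,6-tris(tert-butyldimethylsilyloxy)benzene-1,3,5-tricarbaldehyde | O=Cc1c(O[Si](C)(C)C(C)(C)C)c(C=O)c(O[Si](C)(C)C(C)(C)C)c(C=O)c1O[Si](C)(C)C(C)(C)C
F3 | step 1 | racemic 2,4,6-tris(tert-butyldimethylsilyloxy)-5-(1-hydroxy-3-methylbutyl)benzene-1,3-dicarbaldehyde | CC(C)CC(O)c1c(O[Si](C)(C)C(C)(C)C)c(C=O)c(O[Si](C)(C)C(C)(C)C)c(C=O)c1O[Si](C)(C)C(C)(C)C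
F4 | step 2 | 2,4,6-trihydroxy-5-[(Z)-3-methylbut-1-en-1-yl]benzene-1,3-dicarbaldehyde | CC(C)/C=C\c1c(O)c(C=O)c(O)c(C=O)c1O
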